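**Plan**

1. Retrosynthesis cuts first the two ethyl-ketone C=O bonds of the alcohol half, each back to a 1-propynyl group. This works because both ketone carbons (C3 and C7 of the nonane chain) lie at 6-exo distance from the ester carbonyl oxygen (O=C–O–C5–C4/C6–C3/C7), and the only ring, the 4-pyranone, is remote.
2. Next cuts: the ester C–O bond (acid 35 + diynol 13); in the acid, C4–C5 (β-ketoimide aldol onto pyranone aldehyde 22); the pyranone ring bonds (triketone from a diketone dianion and aldehyde 3); in the diynol, the carbinol–CH(Me) bond (allenylzinc + ynal 11).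
3. Forward: one silyloxy aldehyde 3 feeds both halves. The pyranone, the only ring, is closed early by cyclodehydration; the acid chain is grown from C5 to C1 on it; the halves are joined by Yamaguchi esterification while C5 is still a silyl ether; C5 is then oxidised, C3 unmasked and the two ketones unveiled last.
4. Stereochemistry: acid C6 and one methyl centre of the alcohol half come from methyl (R)-3-hydroxy-2-methylpropanoate; the other methyl centre from (R)-pent-3-yn-2-ol by allenylzinc chirality transfer; C2 from an Evans syn aldol; C4 by 1,3-induction from C2 in the titanium aldol; C3 by 1,3-anti reduction directed from a temporary C5 carbinol.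
5. The C5 ketone (with its labile C4 and C6 neighbours) and the β-acyloxy ketone array are both created only after the ester bond exists.

Key step: step 26

Remark: the carbinol carbon of the alcohol half carries two constitutionally identical, like-configured arms and is not a stereocentre; C1–C6 below mean the heptanoic acid chain.
Remark: (4R)-4-benzyl-3-propanoyl-1,3-oxazolidin-2-one and pent-3-yn-2-one are taken as purchased.

**Step 1**
Reactants: 1 methyl (R)-3-hydroxy-2-methylpropanoate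
Product: 2 methyl (R)-3-[tert-butyl(diphenyl)silyl]oxy-2-methylpropanoate
Conditions: t-BuPh2SiCl, imidazole, CH2Cl2, 0 °C to rt
Reagents that add atoms: tert-butyl(chloro)diphenylsilane, CC(C)(C)[Si](Cl)(c1ccccc1)c1ccccc1
Why: Imidazole-promoted O-silylation of the unhindered primary alcohol is routine and does not touch the α-stereocentre.

**Step 2**
Reactants: 2 silyl ether ester
Product: 3 (R)-3-[tert-butyl(diphenyl)silyl]oxy-2-methylpropanal
Conditions: i-Bu2AlH (1.05 equiv), CH2Cl2, −78 °C; MeOH, then aq. potassium sodium tartrate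
Reagents that add atoms: none
Why: Partial ester reduction with i-Bu2AlH stops at the tetrahedral aluminium hemiacetal at −78 °C, so the aldehyde should form without over-reduction or epimerisation.

**Step 3**
Reactants: 3 silyloxy aldehyde
Product: 4 (S)-tert-butyl[(4,4-dibromo-2-methylbut-3-en-1-yl)oxy]diphenylsilane
Conditions: CBr4, PPh3, CH2Cl2, 0 °C
Reagents that add atoms: tetrabromomethane, BrC(Br)(Br)Br
Why: Ramirez dibromo-olefination, the first half of the Corey–Fuchs sequence, runs under near-neutral Wittig conditions that α-branched β-silyloxy aldehydes tolerate.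

**Step 4**
Reactants: 4 dibromo-olefin
Product: 6 (S)-tert-butyl[(2-methylpent-3-yn-1-yl)oxy]diphenylsilane, via lithium acetylide 5 (not isolated)
Conditions: n-BuLi (2.1 equiv), THF, −78 °C; then MeI, −78 °C to rt
Reagents that add atoms: iodomethane, CI
Why: Second half of the Corey–Fuchs sequence: bromine–lithium exchange and Fritsch–Buttenberg–Wiechell rearrangement give acetylide 5, whose C-methylation installs the 1-propynyl group.

**Step 5**
Reactants: 6 silyl ether alkyne
Product: 7 (S)-2-methylpent-3-yn-1-ol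
Conditions: Bu4NF, THF, rt; careful concentration (volatile product)
Reagents that add atoms: none
Why: Fluoride-induced desilylation frees the primary alcohol, and the internal alkyne and propargylic stereocentre are inert to Bu4NF.

**Step 6**
Reactants: 8 pent-3-yn-2-one
Product: 9 (R)-pent-3-yn-2-ol
Conditions: Ru(p-cymene)[(R,R)-TsDPEN] (0.5 mol%), i-PrOH, rt
Reagents that add atoms: none
Why: Noyori asymmetric transfer hydrogenation of an alkynyl ketone, in which the alkynyl group takes the place of the aryl group of aryl ketones, so the (R,R)-ligand should set the (R)-carbinol.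

**Step 7**
Reactants: 9 (R)-propargylic alcohol
Product: 10 (R)-pent-3-yn-2-yl methanesulfonate
Conditions: MsCl, Et3N, CH2Cl2, −78 °C; used without purification
Reagents that add atoms: methanesulfonyl chloride, CS(=O)(=O)Cl
Why: O-Sulfonylation forms only the O–S bond, so the carbinol configuration is retained in the mesylate needed for the palladium step.

**Step 8**
Reactants: 7 (S)-ynol
Product: 11 (S)-2-methylpent-3-ynal
Conditions: Dess–Martin periodinane, NaHCO3, CH2Cl2, 0 °C; cold work-up, solution used at once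
Reagents that add atoms: none
Why: Buffered Dess–Martin oxidation is non-basic, which should keep the α-alkynyl aldehyde from enolising to the allenal or racemising before use.

**Step 9**
Reactants: 10 (R)-mesylate; 11 (S)-ynal
Product: 13 (4S,6S)-4,6-dimethylnona-2,7-diyn-5-ol, via ethyl(penta-2,3-dien-2-yl)zinc 12 (not isolated)
Conditions: Pd(OAc)2 (5 mol%), PPh3 (5 mol%), Et2Zn (3 equiv), THF, −78 to −20 °C
Reagents that add atoms: none
Why: Palladium-catalysed allenylzinc propargylation of an aldehyde: zerovalent palladium formed in situ displaces the mesylate in an anti SN2' sense, transmetalation gives the configurationally defined allenylzinc 12, and its SE2' addition through a cyclic transition state transfers the axial chirality to the new methyl-bearing carbon (S, net inversion at the mesylate carbon), while the carbinol carbon formed carries two identical arms and is not a stereocentre.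

**Step 10**
Reactants: 14 pentan-3-one; 15 ethyl propanoate
Product: 16 4-methylheptane-3,5-dione
Conditions: NaH, THF, reflux; aq. HCl work-up
Reagents that add atoms: none
Why: Crossed Claisen condensation of the ketone enolate with the ester, driven by deprotonation of the 1,3-diketone formed.

**Step 11**
Reactants: 16 diketone; 3 silyloxy aldehyde
Product: 18 (8R)-9-[tert-butyl(diphenyl)silyl]oxy-7-hydroxy-4,6,8-trimethylnonane-3,5-dione (epimers at C4/C6/C7), via dilithium diketone dianion 17 (not isolated)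
Conditions: LiN(i-Pr)2 (2.1 equiv), THF, −78 to 0 °C; then 3, −78 °C; aqueous quench
Reagents that add atoms: none
Why: Aldol addition of the 1,3-diketone dianion through its terminal, more nucleophilic carbon; the three uncontrolled centres all become sp2 in steps 12 and 13, whereas the C8 centre from 3 is carried through unchanged.

**Step 12**
Reactants: 18 β-hydroxy diketone
Product: 19 (8R)-9-[tert-butyl(diphenyl)silyl]oxy-4,6,8-trimethylnonane-3,5,7-trione
Conditions: Dess–Martin periodinane, NaHCO3, CH2Cl2, rt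
Reagents that add atoms: none
Why: Dess–Martin oxidation gives the 1,3,5-triketone under buffered conditions that should not enolise the new ketone towards C8.

**Step 13**
Reactants: 19 triketone
Product: 20 2-{(2R)-1-[tert-butyl(diphenyl)silyl]oxypropan-2-yl}-6-ethyl-3,5-dimethyl-4H-pyran-4-one
Conditions: PPh3, CCl4, THF, rt
Reagents that add atoms: none
Why: Cyclodehydration of the 1,3,5-triketone to the 4-pyranone: PPh3/CCl4 turns one terminal enol oxygen into an oxyphosphonium leaving group that the other terminal enol oxygen displaces (six-membered ring by addition–elimination), at room temperature and without strong acid or base.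

**Step 14**
Reactants: 20 pyranone silyl ether
Product: 21 2-ethyl-6-[(2R)-1-hydroxypropan-2-yl]-3,5-dimethyl-4H-pyran-4-one
Conditions: Bu4NF, AcOH, THF, 0 °C to rt
Reagents that add atoms: none
Why: Buffered fluoride desilylation; the stereocentre is flanked only by the pyranone and a CH2O group here and is not labile.

**Step 15**
Reactants: 21 pyranone alcohol
Product: 22 (2S)-2-(6-ethyl-3,5-dimethyl-4-oxo-4H-pyran-2-yl)propanal
Conditions: Dess–Martin periodinane, NaHCO3, CH2Cl2, 0 °C; used at once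
Reagents that add atoms: none
Why: Buffered Dess–Martin oxidation makes the α-pyranonyl aldehyde without base, so its acidic C–H is not exposed to enolisation before the next step.

**Step 16**
Reactants: 23 (4R)-4-benzyl-3-propanoyl-1,3-oxazolidin-2-one; 24 propanal
Product: 26 (4R)-4-benzyl-3-[(2R,3S)-3-hydroxy-2-methylpentanoyl]-1,3-oxazolidin-2-one, via dibutylboron enolate 25 (not isolated)
Conditions: Bu2BOTf, i-Pr2NEt, CH2Cl2, 0 °C; then 24, −78 to 0 °C; H2O2, MeOH, pH 7 buffer
Reagents that add atoms: none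
Why: Evans syn aldol: the (Z)-boron enolate reacts through a Zimmerman–Traxler chair on the face opposite the benzyl group, setting the methyl centre that becomes C2 of the acid as (R).

**Step 17**
Reactants: 26 syn aldol adduct
Product: 27 (4R)-4-benzyl-3-[(2R)-2-methyl-3-oxopentanoyl]-1,3-oxazolidin-2-one
Conditions: Dess–Martin periodinane, NaHCO3, CH2Cl2, rt
Reagents that add atoms: none
Why: Dess–Martin oxidation gives the β-ketoimide, whose C2–H is held in the imide plane by allylic strain and therefore resists enolisation.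

**Step 18**
Reactants: 27 β-ketoimide; 22 pyranone aldehyde
Product: 29 (4R)-4-benzyl-3-[(2R,4R,5S,6R)-6-(6-ethyl-3,5-dimethyl-4-oxo-4H-pyran-2-yl)-5-hydroxy-2,4-dimethyl-3-oxoheptanoyl]-1,3-oxazolidin-2-one, via trichlorotitanium enolate 28 (not isolated)
Conditions: TiCl4, i-Pr2NEt, CH2Cl2, −78 to −10 °C; then 22, −78 °C
Reagents that add atoms: none
Why: Titanium-mediated syn,syn aldol of the β-ketoimide: the chelated (Z)-enolate 28 adds through a closed transition state on the face dictated by the C2 methyl centre, setting C4 (2,4-syn) and the temporary C5 carbinol (4,5-syn, the anti-Felkin sense that (Z)-enolates normally favour with α-methyl aldehydes), while C6 is brought in from 22.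

**Step 19**
Reactants: 29 β-hydroxy ketoimide
Product: 31 (3R,4R,5S,6R)-6-[(1R)-1-(6-ethyl-3,5-dimethyl-4-oxo-4H-pyran-2-yl)ethyl]-4-hydroxy-3,5-dimethyloxan-2-one, via diol imide 30 (not isolated)
Conditions: Me4NBH(OAc)3, MeCN/AcOH (1:1), −25 °C; aq. potassium sodium tartrate; then crude in CH2Cl2, DBU (0.2 equiv), rt
Reagents that add atoms: none
Why: Evans–Saksena reduction: the C5 hydroxyl binds the acetoxyborohydride and delivers hydride intramolecularly to give the 3,5-anti diol (sets C3), and the C5 hydroxyl then displaces the oxazolidinone to form the δ-lactone, which tells the two hydroxyls apart.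

**Step 20**
Reactants: 31 hydroxy lactone (C3–OH free)
Product: 32 (3R,4R,5R,6R)-4-[tert-butyl(dimethyl)silyl]oxy-6-[(1R)-1-(6-ethyl-3,5-dimethyl-4-oxo-4H-pyran-2-yl)ethyl]-3,5-dimethyloxan-2-one
Conditions: t-BuMe2SiOTf, 2,6-lutidine, CH2Cl2, −78 to 0 °C
Reagents that add atoms: tert-butyldimethylsilyl trifluoromethanesulfonate, CC(C)(C)[Si](C)(C)OS(=O)(=O)C(F)(F)F
Why: Silyl triflate silylation of the hindered secondary alcohol; lactone and pyranone are stable to 2,6-lutidine.

**Step 21**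
Reactants: 32 silylated lactone
Product: 35 (2R,3R,4R,5R,6R)-3-[tert-butyl(dimethyl)silyl]oxy-6-(6-ethyl-3,5-dimethyl-4-oxo-4H-pyran-2-yl)-2,4-dimethyl-5-(triethylsilyl)oxyheptanoic acid, via lithium hydroxy carboxylate 33 (not isolated), via triethylsilyl ester 34 (not isolated)
Conditions: LiOH, THF/H2O, 0 °C; evaporation, toluene azeotrope; Et3SiOTf, 2,6-lutidine, CH2Cl2, −78 to 0 °C; pH 5 buffer work-up
Reagents that add atoms: lithium hydroxide, [Li+].[OH-]; triethylsilyl trifluoromethanesulfonate, CC[Si](CC)(CC)OS(=O)(=O)C(F)(F)F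
Why: Lactone saponification, silylation of both the freed C5 hydroxyl and the carboxylate, then selective hydrolysis of the far more labile silyl ester, a standard way to open a δ-lactone without relactonisation.

**Step 22**
Reactants: 35 acid; 13 diynol
Product: 37 (4S,6S)-4,6-dimethylnona-2,7-diyn-5-yl (2R,3R,4R,5R,6R)-3-[tert-butyl(dimethyl)silyl]oxy-6-(6-ethyl-3,5-dimethyl-4-oxo-4H-pyran-2-yl)-2,4-dimethyl-5-(triethylsilyl)oxyheptanoate, via mixed anhydride 36 (not isolated)
Conditions: 2,4,6-Cl3C6H2COCl, Et3N, THF, rt; then 13, DMAP, toluene, rt to 40 °C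
Reagents that add atoms: none
Why: Yamaguchi esterification via the mixed anhydride and the acylpyridinium ion; with C5 still a silyl ether there is no δ-keto group that could close to an enol lactone or epimerise at C6 under DMAP/Et3N.

**Step 23**
Reactants: 37 bis-silylated ester
Product: 38 (4S,6S)-4,6-dimethylnona-2,7-diyn-5-yl (2R,3R,4R,5R,6R)-3-[tert-butyl(dimethyl)silyl]oxy-6-(6-ethyl-3,5-dimethyl-4-oxo-4H-pyran-2-yl)-5-hydroxy-2,4-dimethylheptanoate
Conditions: pyridinium p-toluenesulfonate (cat.), MeOH/CH2Cl2, 0 °C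
Reagents that add atoms: none
Why: Selective desilylation: acid-catalysed methanolysis removes the secondary triethylsilyl ether much faster than the more hindered tert-butyldimethylsilyl ether.

**Step 24**
Reactants: 38 C5 alcohol
Product: 39 (4S,6S)-4,6-dimethylnona-2,7-diyn-5-yl (2R,3R,4S,6S)-3-[tert-butyl(dimethyl)silyl]oxy-6-(6-ethyl-3,5-dimethyl-4-oxo-4H-pyran-2-yl)-2,4-dimethyl-5-oxoheptanoate
Conditions: Dess–Martin periodinane, NaHCO3, CH2Cl2, 0 °C to rt
Reagents that add atoms: none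
Why: Buffered Dess–Martin oxidation creates the C5 ketone late and without base, so the flanking C4 and C6 centres should not epimerise.

**Step 25**
Reactants: 39 silylated keto ester
Product: 40 (4S,6S)-4,6-dimethylnona-2,7-diyn-5-yl (2R,3R,4S,6S)-6-(6-ethyl-3,5-dimethyl-4-oxo-4H-pyran-2-yl)-3-hydroxy-2,4-dimethyl-5-oxoheptanoate
Conditions: HF·pyridine, pyridine, THF, 0 °C to rt
Reagents that add atoms: none
Why: Buffered HF·pyridine desilylation is mildly acidic, which avoids β-elimination and retro-aldol cleavage of the β-hydroxy ketone and ester.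

**Step 26**
Reactants: 40 diynyl ester
Product: 42 (4R,6R)-4,6-dimethyl-3,7-dioxononan-5-yl (2R,3R,4S,6S)-6-(6-ethyl-3,5-dimethyl-4-oxo-4H-pyran-2-yl)-3-hydroxy-2,4-dimethyl-5-oxoheptanoate, via mono-ketone 41 (not isolated)
Conditions: Ph3PAuNTf2 (5 mol%), H2O (10 equiv), 1,4-dioxane, rt
Reagents that add atoms: water, O
Why: Ph3PAuNTf2 (monovalent gold) π-activates one alkyne and the ester carbonyl oxygen adds to the nearer alkyne carbon in a 6-exo-dig mode to give a vinylgold dioxanylium ion; water adds at the former carbonyl carbon, and protodeauration and collapse of the hemi-orthoester with the enol as leaving group return the ester on the carbinol oxygen and release the ethyl ketone, after which the same ester serves the second arm via 41. The closest known reaction type is the carbonyl-assisted gold hydration of propargylic and homopropargylic carboxylates, together with the 6-exo cyclisation of homopropargylic carbonates; using one ester for two alkynes in turn is an extension of it. No ring persists in the product, the only closure being the transient six-membered 6-exo-dig dioxanylium ring, and no stereocentre is created. The step needs oxygen at the proximal alkyne carbon of each arm, which is secured because that carbon lies at 6-exo distance from the ester carbonyl oxygen while the 7-endo and undirected modes should be slower. The methyl-bearing carbons stay sp3 throughout, because the released enol is formed towards the future ethyl group, and the near-neutral medium should spare the β-acyloxy ketone array, the C3 carbinol and the C4/C6 centres.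

**Compound list**

1 | methyl (R)-3-hydroxy-2-methylpropanoate | COC(=O)[C@H](C)CO | starting material
2 | methyl (R)-3-[tert-butyl(diphenyl)silyl]oxy-2-methylpropanoate | COC(=O)[C@H](C)CO[Si](c1ccccc1)(c1ccccc1)C(C)(C)C | intermediate
3 | (R)-3-[tert-butyl(diphenyl)silyl]oxy-2-methylpropanal | O=C[C@H](C)CO[Si](c1ccccc1)(c1ccccc1)C(C)(C)C | intermediate
4 | (S)-tert-butyl[(4,4-dibromo-2-methylbut-3-en-1-yl)oxy]diphenylsilane | BrC(Br)=C[C@H](C)CO[Si](c1ccccc1)(c1ccccc1)C(C)(C)C | intermediate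
5 | lithium (S)-4-[tert-butyl(diphenyl)silyl]oxy-3-methylbut-1-yn-1-ide | [Li]C#C[C@H](C)CO[Si](c1ccccc1)(c1ccccc1)C(C)(C)C | intermediate
6 | (S)-tert-butyl[(2-methylpent-3-yn-1-yl)oxy]diphenylsilane | CC#C[C@H](C)CO[Si](c1ccccc1)(c1ccccc1)C(C)(C)C | intermediate
7 | (S)-2-methylpent-3-yn-1-ol | CC#C[C@H](C)CO | intermediate
8 | pent-3-yn-2-one | CC#CC(C)=O | starting material
9 | (R)-pent-3-yn-2-ol | CC#C[C@@H](C)O | intermediate
10 | (R)-pent-3-yn-2-yl methanesulfonate | CC#C[C@@H](C)OS(C)(=O)=O | intermediate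
11 | (S)-2-methylpent-3-ynal | CC#C[C@H](C)C=O | intermediate
12 | ethyl[(aS)-penta-2,3-dien-2-yl]zinc | CC([Zn]CC)=[C@@]=C(C)[H] | intermediate
13 | (4S,6S)-4,6-dimethylnona-2,7-diyn-5-ol | CC#C[C@H](C)C(O)[C@@H](C)C#CC | intermediate
14 | pentan-3-one | CCC(=O)CC | starting material
15 | ethyl propanoate | CCOC(=O)CC | starting material
16 | 4-methylheptane-3,5-dione | CCC(=O)C(C)C(=O)CC | intermediate
17 | dilithium 4-methylhepta-2,4-diene-3,5-diolate (dianion of 16) | CC=C(O[Li])C(C)=C(O[Li])CC | intermediate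
18 | (8R)-9-[tert-butyl(diphenyl)silyl]oxy-7-hydroxy-4,6,8-trimethylnonane-3,5-dione (epimers at C4/C6/C7) | CCC(=O)C(C)C(=O)C(C)C(O)[C@H](C)CO[Si](c1ccccc1)(c1ccccc1)C(C)(C)C | intermediate
19 | (8R)-9-[tert-butyl(diphenyl)silyl]oxy-4,6,8-trimethylnonane-3,5,7-trione | CCC(=O)C(C)C(=O)C(C)C(=O)[C@H](C)CO[Si](c1ccccc1)(c1ccccc1)C(C)(C)C | intermediate
20 | 2-{(2R)-1-[tert-butyl(diphenyl)silyl]oxypropan-2-yl}-6-ethyl-3,5-dimethyl-4H-pyran-4-one | CCc1oc([C@H](C)CO[Si](c2ccccc2)(c2ccccc2)C(C)(C)C)c(C)c(=O)c1C | intermediate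
21 | 2-ethyl-6-[(2R)-1-hydroxypropan-2-yl]-3,5-dimethyl-4H-pyran-4-one | CCc1oc([C@H](C)CO)c(C)c(=O)c1C | intermediate
22 | (2S)-2-(6-ethyl-3,5-dimethyl-4-oxo-4H-pyran-2-yl)propanal | CCc1oc([C@H](C)C=O)c(C)c(=O)c1C | intermediate
23 | (4R)-4-benzyl-3-propanoyl-1,3-oxazolidin-2-one | CCC(=O)N1[C@H](Cc2ccccc2)COC1=O | starting material
24 | propanal | CCC=O | starting material
25 | dibutylboron (Z)-enolate of 23 | C/C=C(\OB(CCCC)CCCC)N1[C@H](Cc2ccccc2)COC1=O | intermediate
26 | (4R)-4-benzyl-3-[(2R,3S)-3-hydroxy-2-methylpentanoyl]-1,3-oxazolidin-2-one | O=C(N1[C@H](Cc2ccccc2)COC1=O)[C@H](C)[C@@H](O)CC | intermediate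
27 | (4R)-4-benzyl-3-[(2R)-2-methyl-3-oxopentanoyl]-1,3-oxazolidin-2-one | O=C(N1[C@H](Cc2ccccc2)COC1=O)[C@H](C)C(=O)CC | intermediate
28 | trichlorotitanium (Z)-enolate of 27 | C/C=C(\O[Ti](Cl)(Cl)Cl)[C@@H](C)C(=O)N1[C@H](Cc2ccccc2)COC1=O | intermediate
29 | (4R)-4-benzyl-3-[(2R,4R,5S,6R)-6-(6-ethyl-3,5-dimethyl-4-oxo-4H-pyran-2-yl)-5-hydroxy-2,4-dimethyl-3-oxoheptanoyl]-1,3-oxazolidin-2-one | O=C(N1[C@H](Cc2ccccc2)COC1=O)[C@H](C)C(=O)[C@H](C)[C@@H](O)[C@@H](C)c1oc(CC)c(C)c(=O)c1C | intermediate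
30 | (4R)-4-benzyl-3-[(2R,3R,4R,5R,6R)-6-(6-ethyl-3,5-dimethyl-4-oxo-4H-pyran-2-yl)-3,5-dihydroxy-2,4-dimethylheptanoyl]-1,3-oxazolidin-2-one | O=C(N1[C@H](Cc2ccccc2)COC1=O)[C@H](C)[C@H](O)[C@H](C)[C@@H](O)[C@@H](C)c1oc(CC)c(C)c(=O)c1C | intermediate
31 | (3R,4R,5S,6R)-6-[(1R)-1-(6-ethyl-3,5-dimethyl-4-oxo-4H-pyran-2-yl)ethyl]-4-hydroxy-3,5-dimethyloxan-2-one | O=C1[C@H](C)[C@H](O)[C@H](C)[C@@H](O1)[C@@H](C)c2oc(CC)c(C)c(=O)c2C | intermediate
32 | (3R,4R,5R,6R)-4-[tert-butyl(dimethyl)silyl]oxy-6-[(1R)-1-(6-ethyl-3,5-dimethyl-4-oxo-4H-pyran-2-yl)ethyl]-3,5-dimethyloxan-2-one | O=C1[C@H](C)[C@H](O[Si](C)(C)C(C)(C)C)[C@H](C)[C@@H](O1)[C@@H](C)c2oc(CC)c(C)c(=O)c2C | intermediate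
33 | lithium (2R,3R,4R,5R,6R)-3-[tert-butyl(dimethyl)silyl]oxy-6-(6-ethyl-3,5-dimethyl-4-oxo-4H-pyran-2-yl)-5-hydroxy-2,4-dimethylheptanoate | [Li+].[O-]C(=O)[C@H](C)[C@H](O[Si](C)(C)C(C)(C)C)[C@H](C)[C@@H](O)[C@@H](C)c1oc(CC)c(C)c(=O)c1C | intermediate
34 | triethylsilyl (2R,3R,4R,5R,6R)-3-[tert-butyl(dimethyl)silyl]oxy-6-(6-ethyl-3,5-dimethyl-4-oxo-4H-pyran-2-yl)-2,4-dimethyl-5-(triethylsilyl)oxyheptanoate | CC[Si](CC)(CC)OC(=O)[C@H](C)[C@H](O[Si](C)(C)C(C)(C)C)[C@H](C)[C@@H](O[Si](CC)(CC)CC)[C@@H](C)c1oc(CC)c(C)c(=O)c1C | intermediate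
35 | (2R,3R,4R,5R,6R)-3-[tert-butyl(dimethyl)silyl]oxy-6-(6-ethyl-3,5-dimethyl-4-oxo-4H-pyran-2-yl)-2,4-dimethyl-5-(triethylsilyl)oxyheptanoic acid | OC(=O)[C@H](C)[C@H](O[Si](C)(C)C(C)(C)C)[C@H](C)[C@@H](O[Si](CC)(CC)CC)[C@@H](C)c1oc(CC)c(C)c(=O)c1C | intermediate
36 | mixed anhydride of 35 with 2,4,6-trichlorobenzoic acid | O=C(OC(=O)[C@H](C)[C@H](O[Si](C)(C)C(C)(C)C)[C@H](C)[C@@H](O[Si](CC)(CC)CC)[C@@H](C)c1oc(CC)c(C)c(=O)c1C)c1c(Cl)cc(Cl)cc1Cl | intermediate
37 | (4S,6S)-4,6-dimethylnona-2,7-diyn-5-yl (2R,3R,4R,5R,6R)-3-[tert-butyl(dimethyl)silyl]oxy-6-(6-ethyl-3,5-dimethyl-4-oxo-4H-pyran-2-yl)-2,4-dimethyl-5-(triethylsilyl)oxyheptanoate | CC#C[C@H](C)C(OC(=O)[C@H](C)[C@H](O[Si](C)(C)C(C)(C)C)[C@H](C)[C@@H](O[Si](CC)(CC)CC)[C@@H](C)c1oc(CC)c(C)c(=O)c1C)[C@@H](C)C#CC | intermediate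
38 | (4S,6S)-4,6-dimethylnona-2,7-diyn-5-yl (2R,3R,4R,5R,6R)-3-[tert-butyl(dimethyl)silyl]oxy-6-(6-ethyl-3,5-dimethyl-4-oxo-4H-pyran-2-yl)-5-hydroxy-2,4-dimethylheptanoate | CC#C[C@H](C)C(OC(=O)[C@H](C)[C@H](O[Si](C)(C)C(C)(C)C)[C@H](C)[C@@H](O)[C@@H](C)c1oc(CC)c(C)c(=O)c1C)[C@@H](C)C#CC | intermediate
39 | (4S,6S)-4,6-dimethylnona-2,7-diyn-5-yl (2R,3R,4S,6S)-3-[tert-butyl(dimethyl)silyl]oxy-6-(6-ethyl-3,5-dimethyl-4-oxo-4H-pyran-2-yl)-2,4-dimethyl-5-oxoheptanoate | CC#C[C@H](C)C(OC(=O)[C@H](C)[C@H](O[Si](C)(C)C(C)(C)C)[C@H](C)C(=O)[C@@H](C)c1oc(CC)c(C)c(=O)c1C)[C@@H](C)C#CC | intermediate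
40 | (4S,6S)-4,6-dimethylnona-2,7-diyn-5-yl (2R,3R,4S,6S)-6-(6-ethyl-3,5-dimethyl-4-oxo-4H-pyran-2-yl)-3-hydroxy-2,4-dimethyl-5-oxoheptanoate | CC#C[C@H](C)C(OC(=O)[C@H](C)[C@H](O)[C@H](C)C(=O)[C@@H](C)c1oc(CC)c(C)c(=O)c1C)[C@@H](C)C#CC | intermediate
41 | (4R,6S)-4,6-dimethyl-3-oxonon-7-yn-5-yl (2R,3R,4S,6S)-6-(6-ethyl-3,5-dimethyl-4-oxo-4H-pyran-2-yl)-3-hydroxy-2,4-dimethyl-5-oxoheptanoate (either arm hydrated first; C5 of the nonynyl part unspecified) | CCC(=O)[C@H](C)C(OC(=O)[C@H](C)[C@H](O)[C@H](C)C(=O)[C@@H](C)c1oc(CC)c(C)c(=O)c1C)[C@@H](C)C#CC | intermediate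
42 | (4R,6R)-4,6-dimethyl-3,7-dioxononan-5-yl (2R,3R,4S,6S)-6-(6-ethyl-3,5-dimethyl-4-oxo-4H-pyran-2-yl)-3-hydroxy-2,4-dimethyl-5-oxoheptanoate | CCC(=O)[C@H](C)C(OC(=O)[C@H](C)[C@H](O)[C@H](C)C(=O)[C@@H](C)c1oc(CC)c(C)c(=O)c1C)[C@@H](C)C(=O)CC | target

**Step count**

Total: 26 steps. Longest linear sequence: 16 steps (steps 1, 2, 11–15, 18–26; 1 → 2 → 3 → 18 → 19 → 20 → 21 → 22 → 29 → 31 → 32 → 35 → 37 → 38 → 39 → 40 → 42).

**Three steps most likely to fail**

Step 26. What may go wrong: participation by the hindered ester carbonyl may be too slow, so that undirected hydration puts oxygen on the distal alkyne carbon; or the cationic gold may be held by the pyranone and the β-hydroxy ketone long enough for acid-promoted epimerisation at C6 to set in. Fallback: the two ketones are unveiled before the acid is attached, with a sacrificial carbonate as the delivering group. It sets out from diynol 13 (and later uses acid 35) and rejoins the route at target 42. The lithium alkoxide of 13 (n-BuLi, THF, −78 °C) is acylated with benzyl chloroformate to the benzyl diynyl carbonate F1. Carbonate-assisted hydration (Ph3PAuNTf2, H2O, dioxane), the best documented 6-exo case for homopropargylic systems, should give the diketo benzyl carbonate F2. Neutral hydrogenolysis (H2, Pd on carbon, EtOAc) should give the hydroxy diketone F3. Yamaguchi esterification of F3 with 35 gives the bis-silylated diketo ester F4; pyridinium p-toluenesulfonate in MeOH gives the C5 alcohol F5; Dess–Martin oxidation gives the C5 ketone F6; HF·pyridine then gives 42. The price is a slower acylation of a carbinol that is prone to retro-aldol cleavage.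

Step 18. What may go wrong: the α-pyranonyl aldehyde may enolise under TiCl4/amine (loss of configuration at C6), or the pyranone carbonyl may bind titanium and erode the face selectivity of the enolate. Fallback: the C1–C4 unit is built on 22 by two reagent-controlled crotylborations, which are non-basic. It sets out from 22 and returns at acid 35. (Z)-Crotyldiisopinocampheylborane, of the pinene antipode that gives the 4,5-syn adduct with the C5 hydroxyl anti to the C6 methyl, should give the homoallylic alcohol F7. Et3SiOTf/2,6-lutidine gives the triethylsilyl ether F8, and OsO4 (cat.)/NaIO4/2,6-lutidine cleaves the vinyl group to the C3 aldehyde F9. (E)-Crotyldiisopinocampheylborane, of the antipode that overrides the Felkin bias, should give the 2,3-anti-3,4-anti alcohol F10. t-BuMe2SiOTf gives the silyl ether F11; a second OsO4/NaIO4 cleavage gives the C1 aldehyde F12; Pinnick oxidation (NaClO2, NaH2PO4, 2-methylbut-2-ene) gives 35.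

Step 9. What may go wrong: the α-alkynyl aldehyde 11 may racemise or isomerise to the allenal before or during the addition. Fallback: the allenylzinc is added to a robust β-silyloxy aldehyde and the second propynyl group is made afterwards. Because the two ends of the hydroxy ester then exchange roles, the (S)-hydroxy ester is needed. It sets out from mesylate 10 (with purchased methyl (S)-3-hydroxy-2-methylpropanoate) and returns at 13. Silylation and i-Bu2AlH reduction as in steps 1 and 2 give the (S)-silyl ester F13 and the (S)-silyloxy aldehyde F14. Addition of 10 under Pd(OAc)2/PPh3/Et2Zn (via 12) should give the anti,syn homopropargylic alcohol F15 (matched, Felkin). 4-Methoxybenzyl trichloroacetimidate with catalytic camphorsulfonic acid gives the 4-methoxybenzyl ether F16; Bu4NF gives the primary alcohol F17; Dess–Martin oxidation gives the aldehyde F18; CBr4/PPh3 gives the dibromo-olefin F19; n-BuLi then MeI gives the diyne 4-methoxybenzyl ether F20; DDQ in wet CH2Cl2 gives 13. The carbinol configuration of F15 to F19 does not matter, because that carbon stops being a stereocentre in F20.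

**Further compounds**

F1 | step 26 | benzyl (4S,6S)-4,6-dimethylnona-2,7-diyn-5-yl carbonate | CC#C[C@H](C)C(OC(=O)OCc1ccccc1)[C@@H](C)C#CC
F2 | step 26 | benzyl (4R,6R)-4,6-dimethyl-3,7-dioxononan-5-yl carbonate | CCC(=O)[C@H](C)C(OC(=O)OCc1ccccc1)[C@@H](C)C(=O)CC
F3 | step 26 | (4R,6R)-5-hydroxy-4,6-dimethylnonane-3,7-dione | CCC(=O)[C@H](C)C(O)[C@@H](C)C(=O)CC
F4 | step 26 | (4R,6R)-4,6-dimethyl-3,7-dioxononan-5-yl (2R,3R,4R,5R,6R)-3-[tert-butyl(dimethyl)silyl]oxy-6-(6-ethyl-3,5-dimethyl-4-oxo-4H-pyran-2-yl)-2,4-dimethyl-5-(triethylsilyl)oxyheptanoate | CCC(=O)[C@H](C)C(OC(=O)[C@H](C)[C@H](O[Si](C)(C)C(C)(C)C)[C@H](C)[C@@H](O[Si](CC)(CC)CC)[C@@H](C)c1oc(CC)c(C)c(=O)c1C)[C@@H](C)C(=O)CC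
F5 | step 26 | (4R,6R)-4,6-dimethyl-3,7-dioxononan-5-yl (2R,3R,4R,5R,6R)-3-[tert-butyl(dimethyl)silyl]oxy-6-(6-ethyl-3,5-dimethyl-4-oxo-4H-pyran-2-yl)-5-hydroxy-2,4-dimethylheptanoate | CCC(=O)[C@H](C)C(OC(=O)[C@H](C)[C@H](O[Si](C)(C)C(C)(C)C)[C@H](C)[C@@H](O)[C@@H](C)c1oc(CC)c(C)c(=O)c1C)[C@@H](C)C(=O)CC
F6 | step 26 | (4R,6R)-4,6-dimethyl-3,7-dioxononan-5-yl (2R,3R,4S,6S)-3-[tert-butyl(dimethyl)silyl]oxy-6-(6-ethyl-3,5-dimethyl-4-oxo-4H-pyran-2-yl)-2,4-dimethyl-5-oxoheptanoate | CCC(=O)[C@H](C)C(OC(=O)[C@H](C)[C@H](O[Si](C)(C)C(C)(C)C)[C@H](C)C(=O)[C@@H](C)c1oc(CC)c(C)c(=O)c1C)[C@@H](C)C(=O)CC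
F7 | step 18 | 2-ethyl-6-[(2R,3R,4S)-3-hydroxy-4-methylhex-5-en-2-yl]-3,5-dimethyl-4H-pyran-4-one | C=C[C@H](C)[C@@H](O)[C@@H](C)c1oc(CC)c(C)c(=O)c1C
F8 | step 18 | 2-ethyl-3,5-dimethyl-6-[(2R,3R,4S)-4-methyl-3-(triethylsilyl)oxyhex-5-en-2-yl]-4H-pyran-4-one | C=C[C@H](C)[C@@H](O[Si](CC)(CC)CC)[C@@H](C)c1oc(CC)c(C)c(=O)c1C
F9 | step 18 | (2R,3S,4R)-4-(6-ethyl-3,5-dimethyl-4-oxo-4H-pyran-2-yl)-2-methyl-3-(triethylsilyl)oxypentanal | O=C[C@H](C)[C@@H](O[Si](CC)(CC)CC)[C@@H](C)c1oc(CC)c(C)c(=O)c1C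
F10 | step 18 | 2-ethyl-6-[(2R,3R,4S,5S,6S)-5-hydroxy-4,6-dimethyl-3-(triethylsilyl)oxyoct-7-en-2-yl]-3,5-dimethyl-4H-pyran-4-one | C=C[C@H](C)[C@H](O)[C@H](C)[C@@H](O[Si](CC)(CC)CC)[C@@H](C)c1oc(CC)c(C)c(=O)c1C
F11 | step 18 | 2-{(2R,3R,4S,5S,6S)-5-[tert-butyl(dimethyl)silyl]oxy-4,6-dimethyl-3-(triethylsilyl)oxyoct-7-en-2-yl}-6-ethyl-3,5-dimethyl-4H-pyran-4-one | C=C[C@H](C)[C@H](O[Si](C)(C)C(C)(C)C)[C@H](C)[C@@H](O[Si](CC)(CC)CC)[C@@H](C)c1oc(CC)c(C)c(=O)c1C
F12 | step 18 | (2R,3R,4R,5R,6R)-3-[tert-butyl(dimethyl)silyl]oxy-6-(6-ethyl-3,5-dimethyl-4-oxo-4H-pyran-2-yl)-2,4-dimethyl-5-(triethylsilyl)oxyheptanal | O=C[C@H](C)[C@H](O[Si](C)(C)C(C)(C)C)[C@H](C)[C@@H](O[Si](CC)(CC)CC)[C@@H](C)c1oc(CC)c(C)c(=O)c1C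
F13 | step 9 | methyl (S)-3-[tert-butyl(diphenyl)silyl]oxy-2-methylpropanoate | COC(=O)[C@@H](C)CO[Si](c1ccccc1)(c1ccccc1)C(C)(C)C
F14 | step 9 | (S)-3-[tert-butyl(diphenyl)silyl]oxy-2-methylpropanal | O=C[C@@H](C)CO[Si](c1ccccc1)(c1ccccc1)C(C)(C)C
F15 | step 9 | (2S,3S,4S)-1-[tert-butyl(diphenyl)silyl]oxy-2,4-dimethylhept-5-yn-3-ol | CC#C[C@H](C)[C@H](O)[C@@H](C)CO[Si](c1ccccc1)(c1ccccc1)C(C)(C)C
F16 | step 9 | tert-butyl{[(2S,3S,4S)-3-(4-methoxybenzyl)oxy-2,4-dimethylhept-5-yn-1-yl]oxy}diphenylsilane | CC#C[C@H](C)[C@H](OCc1ccc(OC)cc1)[C@@H](C)CO[Si](c1ccccc1)(c1ccccc1)C(C)(C)C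
F17 | step 9 | (2S,3S,4S)-3-(4-methoxybenzyl)oxy-2,4-dimethylhept-5-yn-1-ol | CC#C[C@H](C)[C@H](OCc1ccc(OC)cc1)[C@@H](C)CO
F18 | step 9 | (2R,3S,4S)-3-(4-methoxybenzyl)oxy-2,4-dimethylhept-5-ynal | CC#C[C@H](C)[C@H](OCc1ccc(OC)cc1)[C@@H](C)C=O
F19 | step 9 | 1-({[(3S,4R,5S)-1,1-dibromo-3,5-dimethyloct-1-en-6-yn-4-yl]oxy}methyl)-4-methoxybenzene | CC#C[C@H](C)[C@H](OCc1ccc(OC)cc1)[C@@H](C)C=C(Br)Br
F20 | step 9 | 1-({[(4S,6S)-4,6-dimethylnona-2,7-diyn-5-yl]oxy}methyl)-4-methoxybenzene | CC#C[C@H](C)C(OCc1ccc(OC)cc1)[C@@H](C)C#CC
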